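**Retrosynthetic overview**
1. Target ⇐ one-pot removal of three benzyl ethers and one trichloroethyl (TCE) sulfate ester from a 5,7,4'-tri-O-benzyl flavonol that carries 3-OSO3(–) and 3'-OSO2OTCE.
2. 3-O-Sulfate ⇐ new net C3–H sulfoxylation of a flavone: DMDO epoxidation, then eliminative sulfative opening of the 2,3-epoxide with SO3·pyridine (makes C3–O and O–S).
3. 3'-O-Sulfate ⇐ TCE chlorosulfate on the only free phenol of 5,7,4'-tri-O-benzyl-luteolin.
4. Flavone ⇐ I2/DMSO oxidative cyclisation of a 2'-hydroxychalcone ⇐ Claisen–Schmidt condensation of 4',6'-bis(benzyloxy)-2'-hydroxyacetophenone with 4-benzyloxy-3-hydroxybenzaldehyde.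
5. Ring order: A and B rings are bought; the pyranone C ring is closed last and then oxidised at C3.

Assumption: the target has no stereocentre (achiral), so no enantiocontrol is needed; it is delivered as the free bis(hydrogen sulfate) as drawn, liberated from its diammonium salt 12 in the last step.

**Route**

Step 1
Reactants: 1 2',4',6'-trihydroxyacetophenone
Product: 2 1-[2,4-bis(benzyloxy)-6-hydroxyphenyl]ethanone
Conditions: BnBr (2.1 equiv), K2CO3 (2.2 equiv), DMF, 0 °C → rt
Reagents that add atoms: benzyl bromide, BrCc1ccccc1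
Why: Williamson etherification in which the 4-OH and one ortho-OH are alkylated while the remaining ortho-OH stays locked in the hydrogen bond to C=O, so the reaction stops at the 4,6-dibenzyl ether.

Step 2
Reactants: 2 1-[2,4-bis(benzyloxy)-6-hydroxyphenyl]ethanone; 3 4-(benzyloxy)-3-hydroxybenzaldehyde
Product: 4 (E)-1-[2,4-bis(benzyloxy)-6-hydroxyphenyl]-3-[4-(benzyloxy)-3-hydroxyphenyl]prop-2-en-1-one
Conditions: KOH (50% aq., 10 equiv), EtOH, rt, 48 h; then 1 M HCl to pH 5, 0 °C
Reagents that add atoms: none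
Why: Claisen–Schmidt condensation in which the aldehyde's phenoxide is meta to CHO and so does not deactivate it, and E1cB dehydration gives the E-enone.

Step 3
Reactants: 4 (E)-1-[2,4-bis(benzyloxy)-6-hydroxyphenyl]-3-[4-(benzyloxy)-3-hydroxyphenyl]prop-2-en-1-one
Product: 6 5,7-bis(benzyloxy)-2-[4-(benzyloxy)-3-hydroxyphenyl]-4H-chromen-4-one, via flavanone 5 (not isolated)
Conditions: I2 (10 mol %), DMSO, 130 °C, 2–3 h; aq. Na2S2O3 work-up
Reagents that add atoms: none
Why: iodine-catalysed oxidative cyclisation of a 2'-hydroxychalcone (oxa-Michael closure to the flavanone, α-iodination, loss of HI, with DMSO re-oxidising HI) forms the pyranone ring, and catalytic iodine is tolerated by benzyl ethers and the free 3'-OH.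

Step 4
Reactants: 7 2,2,2-trichloroethanol
Product: 8 2,2,2-trichloroethyl chlorosulfate
Conditions: SO2Cl2 (1.0 equiv), pyridine (1.0 equiv), Et2O, −78 °C → rt; distil
Reagents that add atoms: sulfuryl chloride, O=S(=O)(Cl)Cl
Why: nucleophilic substitution at S(VI) that stops at monosubstitution at low temperature because the electron-poor alcohol and the product chlorosulfate are a poor nucleophile/electrophile pair for a second substitution.

Step 5
Reactants: 6 5,7-bis(benzyloxy)-2-[4-(benzyloxy)-3-hydroxyphenyl]-4H-chromen-4-one; 8 2,2,2-trichloroethyl chlorosulfate (1.5 equiv)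
Product: 9 5,7-bis(benzyloxy)-2-[4-(benzyloxy)-3-{[(2,2,2-trichloroethoxy)sulfonyl]oxy}phenyl]-4H-chromen-4-one
Conditions: Et3N (2 equiv), DMAP (0.5 equiv), THF, 0 °C → rt
Reagents that add atoms: none
Why: DMAP-catalysed sulfuryl transfer (O-sulfonylation) to the only free OH gives a neutral, chromatographable protected aryl sulfate diester that is stable to oxidants and acid.

Step 6
Reactants: 9 5,7-bis(benzyloxy)-2-[4-(benzyloxy)-3-{[(2,2,2-trichloroethoxy)sulfonyl]oxy}phenyl]-4H-chromen-4-one
Product: 11 pyridinium 5,7-bis(benzyloxy)-2-[4-(benzyloxy)-3-{[(2,2,2-trichloroethoxy)sulfonyl]oxy}phenyl]-4-oxo-4H-chromen-3-yl sulfate, via flavone epoxide 10 (not isolated)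
Conditions: DMDO (ca. 0.08 M in acetone, freshly prepared, 3 equiv in portions), CH2Cl2, 0 °C → rt, dark; evaporate below 20 °C; then SO3·pyridine (3 equiv), pyridine (10 equiv), dry MeCN, −20 °C → rt
Reagents that add atoms: dimethyldioxirane, CC1(C)OO1; sulfur trioxide–pyridine complex, [O-]S(=O)(=O)[n+]1ccccc1
Why: Proposed new method: net C3–H sulfoxylation of a flavone, in which DMDO epoxidises C2=C3 (known) and the resulting 2-aryl-2-alkoxy oxirane is opened at its acetal-like C2 by SO3/pyridine (O-sulfonation and ionisation to the aryl-stabilised oxocarbenium, or pyridine attack at C2 with SO3 capture of the C3 alkoxide), after which loss of the acidic C3–H with expulsion of pyridine re-forms the pyranone so that the epoxide oxygen becomes the enol sulfate oxygen; the closest known reaction types are the acid-catalysed isomerisation of flavone epoxides to flavonols and the opening of epoxides by SO3·pyridine to β-pyridinio alkyl sulfate betaines, and any epoxide that isomerises to the free 3-ol is sulfated by the same reagent, so both paths converge on 11.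

Step 7
Reactants: 11 pyridinium 5,7-bis(benzyloxy)-2-[4-(benzyloxy)-3-{[(2,2,2-trichloroethoxy)sulfonyl]oxy}phenyl]-4-oxo-4H-chromen-3-yl sulfate
Product: 12 diammonium quercetin 3,3'-bissulfate
Conditions: 10% Pd/C, HCO2NH4 (20 equiv), MeOH/THF 2:1, rt → 40 °C; filter through Celite; Sephadex LH-20 (MeOH/H2O)
Reagents that add atoms: ammonium formate, [NH4+].[O-]C=O
Why: Pd-catalysed transfer hydrogenolysis cleaves the three aryl benzyl ethers and the trichloroethyl ester (C–Cl insertion then β-elimination) while the formate buffer keeps the acid-labile sulfate monoesters as ammonium salts, which like the flavonol core are inert to Pd/H.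

Step 8
Reactants: 12 diammonium quercetin 3,3'-bissulfate
Product: 13 quercetin 3,3'-bissulfate (free bis(hydrogen sulfate), the target)
Conditions: Dowex 50W-X8 (H+ form), H2O, 0–4 °C; immediate freeze-drying; store at −20 °C
Reagents that add atoms: none
Why: cation exchange (NH4+ for H+) on a sulfonic acid resin in the cold followed by immediate lyophilisation delivers the free acid before acid-autocatalysed desulfation can set in.

**Compound list**
1 | 2',4',6'-trihydroxyacetophenone | CC(=O)c1c(O)cc(O)cc1O | starting material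
2 | 1-[2,4-bis(benzyloxy)-6-hydroxyphenyl]ethanone (4',6'-bis(benzyloxy)-2'-hydroxyacetophenone) | CC(=O)c1c(O)cc(OCc2ccccc2)cc1OCc1ccccc1 | intermediate
3 | 4-(benzyloxy)-3-hydroxybenzaldehyde | O=Cc1ccc(OCc2ccccc2)c(O)c1 | starting material
4 | (E)-1-[2,4-bis(benzyloxy)-6-hydroxyphenyl]-3-[4-(benzyloxy)-3-hydroxyphenyl]prop-2-en-1-one | O=C(/C=C/c1ccc(OCc2ccccc2)c(O)c1)c1c(O)cc(OCc2ccccc2)cc1OCc1ccccc1 | intermediate
5 | racemic 5,7-bis(benzyloxy)-2-[4-(benzyloxy)-3-hydroxyphenyl]chroman-4-one (flavanone, not isolated) | O=C1CC(c2ccc(OCc3ccccc3)c(O)c2)Oc2cc(OCc3ccccc3)cc(OCc3ccccc3)c12 | intermediate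
6 | 5,7-bis(benzyloxy)-2-[4-(benzyloxy)-3-hydroxyphenyl]-4H-chromen-4-one | O=c1cc(-c2ccc(OCc3ccccc3)c(O)c2)oc2cc(OCc3ccccc3)cc(OCc3ccccc3)c12 | intermediate
7 | 2,2,2-trichloroethanol | OCC(Cl)(Cl)Cl | starting material
8 | 2,2,2-trichloroethyl chlorosulfate | ClC(Cl)(Cl)COS(=O)(=O)Cl | intermediate
9 | 5,7-bis(benzyloxy)-2-[4-(benzyloxy)-3-{[(2,2,2-trichloroethoxy)sulfonyl]oxy}phenyl]-4H-chromen-4-one | O=c1cc(-c2ccc(OCc3ccccc3)c(OS(=O)(=O)OCC(Cl)(Cl)Cl)c2)oc2cc(OCc3ccccc3)cc(OCc3ccccc3)c12 | intermediate
10 | racemic 2,3-epoxide of 9 (5,7-bis(benzyloxy)-2-aryl-2,3-epoxychroman-4-one, cis-fused oxirane, not isolated) | O=C1C2OC2(c3ccc(OCc4ccccc4)c(OS(=O)(=O)OCC(Cl)(Cl)Cl)c3)Oc3cc(OCc4ccccc4)cc(OCc4ccccc4)c13 | intermediate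
11 | pyridinium 5,7-bis(benzyloxy)-2-[4-(benzyloxy)-3-{[(2,2,2-trichloroethoxy)sulfonyl]oxy}phenyl]-4-oxo-4H-chromen-3-yl sulfate | O=c1c(OS(=O)(=O)[O-])c(-c2ccc(OCc3ccccc3)c(OS(=O)(=O)OCC(Cl)(Cl)Cl)c2)oc2cc(OCc3ccccc3)cc(OCc3ccccc3)c12.c1cc[nH+]cc1 | intermediate
12 | diammonium quercetin 3,3'-bissulfate (diammonium 5,7-dihydroxy-2-[4-hydroxy-3-(sulfonatooxy)phenyl]-4-oxo-4H-chromen-3-yl sulfate) | O=c1c(OS(=O)(=O)[O-])c(-c2ccc(O)c(OS(=O)(=O)[O-])c2)oc2cc(O)cc(O)c12.[NH4+].[NH4+] | intermediate
13 | quercetin 3,3'-bissulfate (5,7-dihydroxy-2-[4-hydroxy-3-(sulfooxy)phenyl]-4-oxo-4H-chromen-3-yl hydrogen sulfate; achiral) | O=c1c(OS(=O)(=O)O)c(-c2ccc(O)c(OS(=O)(=O)O)c2)oc2cc(O)cc(O)c12 | target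

**Step count**
Total steps: 8. Longest linear sequence: 7 steps (steps 1, 2, 3, 5, 6, 7, 8; step 4 is a one-step side branch that makes reagent 8).

**Three steps most likely to fail, with fallbacks**

Step 6 (proposed new method). The epoxide may rearrange, or the sulfative opening may be slow or unselective. The fallback is known chemistry and sets out from 9: epoxidise with DMDO as before to the epoxide 10, then add p-TsOH (5 mol %) in CH2Cl2 at 0 °C to isomerise it to the flavonol 5,7-bis(benzyloxy)-3-hydroxy-2-[4-(benzyloxy)-3-{[(2,2,2-trichloroethoxy)sulfonyl]oxy}phenyl]-4H-chromen-4-one F1, which is isolated by chromatography. The enolic 3-OH of this compound is then O-sulfated with SO3·pyridine in pyridine at rt (standard sulfation of the most reactive flavonol hydroxyl), which comes back to the route at 11.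

Step 7. Debenzylation may stall because of chlorinated fragments or nitrogen bases on the palladium, or the 3-sulfate may be lost. The fallback sets out from 11 and separates the two deprotections: the TCE ester is first removed by reductive β-elimination with Zn dust and HCO2NH4 in MeOH at rt, giving diammonium 5,7,4'-tri-O-benzylquercetin 3,3'-bissulfate F2, which is purified on Sephadex LH-20. The three benzyl ethers are then cleaved on this chloride-free salt with H2 (1 atm) over Pd(OH)2/C in THF/MeOH/H2O at rt, which comes back to the route at 12.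

Step 3. The hot, HI-generating medium may cleave the peri 5-O-benzyl ether or iodinate the free-phenol ring. The fallback sets out from 4 and replaces the one-pot oxidative cyclisation by a stepwise, base-buffered sequence: ring closure by oxa-Michael addition with NaOAc in refluxing EtOH to the flavanone 5, which is isolated here, followed by dehydrogenation of 5 with I2 (1.1 equiv) in pyridine at 90 °C (α-iodination and E2 loss of HI under basic conditions, the classical flavanone-to-flavone protocol that tolerates a 3'-OH/4'-OR B ring). It comes back to the route at 6 and makes no new compound (none, F0).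

**Further compounds**
F1 | step 6 | 5,7-bis(benzyloxy)-3-hydroxy-2-[4-(benzyloxy)-3-{[(2,2,2-trichloroethoxy)sulfonyl]oxy}phenyl]-4H-chromen-4-one | O=c1c(O)c(-c2ccc(OCc3ccccc3)c(OS(=O)(=O)OCC(Cl)(Cl)Cl)c2)oc2cc(OCc3ccccc3)cc(OCc3ccccc3)c12
F2 | step 7 | diammonium 5,7-bis(benzyloxy)-2-[4-(benzyloxy)-3-(sulfonatooxy)phenyl]-4-oxo-4H-chromen-3-yl sulfate | O=c1c(OS(=O)(=O)[O-])c(-c2ccc(OCc3ccccc3)c(OS(=O)(=O)[O-])c2)oc2cc(OCc3ccccc3)cc(OCc3ccccc3)c12.[NH4+].[NH4+]
F0 | step 3 | none | none
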